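**Retrosynthetic overview**

1. Target 28 ⇐ O-debenzylation of 27 ⇐ trans-selective reductive C1-methylation of N-methyl lactam 24 ⇐ Suzuki–Miyaura coupling of C5 bromide 13 with naphthyl boronate 23.
2. The hetero ring (C1, N2, C3, C4, C4a, C8a) is made as lactam 10 by a two-atom ring expansion of the four-membered ring of (R)-1,4-dimethylazetidin-2-one 3: the arene bond C8a–C4a is inserted, as 3,5-dimethoxybenzyne, into the acyl–CH2 bond of the β-lactam (C1–C4 of the target).
3. Enabling feature: C1(=O)–N2(Me)–C3(H)(Me)–C4H2 of the target ring is a complete β-lactam whose C1 and C4 are bridged by the adjacent arene carbons C8a and C4a. The oxygen on C8, next to C8a, polarises the aryne so that C4 bonds to C4a and the acyl carbon C1 ends on C8a; the same C1 carbonyl later directs demethylation at O8 and carries the C1 methylation.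
4. Ring order: benzene ring of 4 (bought) → azetidinone (step 1) → six-membered lactam by ring expansion (step 3); the naphthalene rings are built separately by Wittig olefination and cycloaromatisation (steps 8–9); biaryl bond in step 12.
5. Stereochemistry: C3 comes from (R)-3-aminobutanoic acid; C1 is set last by methyl addition anti to the C3 methyl group.

Key step: step 3

Remark: the SMILES defines C1 and C3 only and leaves the configurationally stable C5–C1' biaryl axis open, so steps 12–14 carry both atropo-diastereomers; both fit the given structure and can be separated by chromatography after step 14 if a single rotamer is wanted.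

**Route**

Step 1
Reactants: 1 (R)-3-aminobutanoic acid
Product: 2 (R)-4-methylazetidin-2-one
Conditions: PPh3 (1.2 equiv), 2,2'-dipyridyl disulfide (1.2 equiv), MeCN (0.01 M), reflux
Reagents that add atoms: none
Why: Phosphine–disulfide carboxyl activation (redox condensation) followed by 4-exo-trig N-acylation under high dilution is an established β-amino acid to β-lactam cyclodehydration and does not touch the stereocentre, which becomes C4 of 2.

Step 2
Reactants: 2 (R)-4-methylazetidin-2-one
Product: 3 (R)-1,4-dimethylazetidin-2-one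
Conditions: NaH (1.2 equiv), MeI (1.5 equiv), THF, 0 °C → rt
Reagents that add atoms: iodomethane, CI
Why: N-Alkylation of the lactam anion (amide N-methylation); the stereocentre is not acidic and is unaffected.

Step 3
Reactants: 3 (R)-1,4-dimethylazetidin-2-one; 4 1-bromo-3,5-dimethoxybenzene
Product: 10 (R)-6,8-dimethoxy-2,3-dimethyl-3,4-dihydroisoquinolin-1(2H)-one, via lithium enolate 5 (not isolated), via 3,5-dimethoxybenzyne 6 (not isolated), via aryllithium adduct 7 (not isolated), via benzocyclobutenoxide 8 (not isolated), via C4-lithiated lactam 9 (not isolated)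
Conditions: LiTMP (3.2 equiv), THF, −78 °C; 3 (2.0 equiv); then 4 (1.0 equiv), −78 → −30 °C; H2O, −78 °C
Reagents that add atoms: none
Why: Proposed new method: LiTMP converts 3 into enolate 5 and dehydrobrominates 4 to aryne 6; carbon C3 of 5 (the future C4) adds to the aryne carbon remote from the flanking methoxy group (future C4a) to give aryllithium 7, which closes onto the strained lactam carbonyl to benzocyclobutenoxide 8, and 8 cleaves the former acyl–Cα bond of the azetidinone to give the six-membered lactam as its benzylic C4 anion 9, protonated on quench. The closest known reaction types are the acyl-alkylation of arynes by β-ketoesters (aryne insertion into a C–C σ bond), the two-carbon ring expansion of cycloalkanone enolates with arynes and the four-centre acyl transfer of the anionic ortho-Fries rearrangement; none has been shown for a lactam enolate. The only ring closed directly is the transient four-membered carbocycle (4-exo-trig attack of the aryl carbanion on C=O); the six-membered ring (C1, N2, C3, C4, C4a, C8a) then arises by cleavage of the bond shared by the two four-membered rings, a net 4 → 6 expansion by the two arene carbons. No stereocentre is created: C3 (R) is carried from 1, sits β to the carbonyl and is never deprotonated. The step needs regioselective aryne capture, secured by the methoxy group on the carbon next to the aryne (the carbanion develops ortho to it, at C8a), and C–C rather than C–N fragmentation of 8, secured by release of both four-membered rings and by the benzylic, amide-conjugated carbanion as leaving group. Attack of the base on the aryne is held back by the hindered amide LiTMP and by the excess of 5.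

Step 4
Reactants: 10 (R)-6,8-dimethoxy-2,3-dimethyl-3,4-dihydroisoquinolin-1(2H)-one
Product: 11 (R)-5-bromo-6,8-dimethoxy-2,3-dimethyl-3,4-dihydroisoquinolin-1(2H)-one
Conditions: NBS (1.05 equiv), MeCN, 0 °C → rt, dark
Reagents that add atoms: N-bromosuccinimide, O=C1CCC(=O)N1Br
Why: Electrophilic aromatic bromination should go to C5, para to the C8 and ortho to the C6 methoxy group, because the only other activated position, C7, is flanked by both methoxy groups.

Step 5
Reactants: 11 (R)-5-bromo-6,8-dimethoxy-2,3-dimethyl-3,4-dihydroisoquinolin-1(2H)-one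
Product: 12 (R)-5-bromo-8-hydroxy-6-methoxy-2,3-dimethyl-3,4-dihydroisoquinolin-1(2H)-one
Conditions: BCl3 (1.5 equiv), CH2Cl2, −78 → 0 °C; then H2O
Reagents that add atoms: none
Why: Lewis acid ether cleavage under chelation control: BCl3 binds the lactam carbonyl and should remove only the methyl group of the adjacent C8 methoxy group, leaving the C6 ether intact.

Step 6
Reactants: 12 (R)-5-bromo-8-hydroxy-6-methoxy-2,3-dimethyl-3,4-dihydroisoquinolin-1(2H)-one
Product: 13 (R)-8-(benzyloxy)-5-bromo-6-methoxy-2,3-dimethyl-3,4-dihydroisoquinolin-1(2H)-one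
Conditions: BnBr (1.3 equiv), K2CO3 (2 equiv), DMF, 60 °C
Reagents that add atoms: benzyl bromide, BrCc1ccccc1
Why: Williamson etherification protects the phenol for the organometallic steps that follow.

Step 7
Reactants: 14 (E)-but-2-enoic acid (crotonic acid); 15 triphenylphosphine hydrobromide
Product: 16 (1-carboxypropan-2-yl)triphenylphosphonium bromide (racemic)
Conditions: MeCN, reflux
Reagents that add atoms: none
Why: Conjugate (phospha-Michael) addition of the phosphine to the protonated enoic acid gives the β-phosphonium salt.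

Step 8
Reactants: 16 (1-carboxypropan-2-yl)triphenylphosphonium bromide; 17 2-bromo-5-methoxybenzaldehyde
Product: 19 4-(2-bromo-5-methoxyphenyl)-3-methylbut-3-enoic acid (E/Z mixture), via phosphorus ylide 18 (not isolated)
Conditions: t-BuOK (2.2 equiv), THF, 0 °C → rt; then aq. HCl
Reagents that add atoms: none
Why: Wittig olefination of the aldehyde with the carboxylate ylide 18 gives the β,γ-unsaturated acid; its E/Z mixture is of no consequence because step 9 equilibrates the double bond.

Step 9
Reactants: 19 4-(2-bromo-5-methoxyphenyl)-3-methylbut-3-enoic acid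
Product: 20 5-bromo-8-methoxy-3-methylnaphthalen-1-yl acetate
Conditions: Ac2O, NaOAc (1.5 equiv), 140 °C
Reagents that add atoms: acetic anhydride, CC(=O)OC(C)=O
Why: Carboxyl activation by Ac2O, intramolecular Friedel–Crafts acylation at the only free ortho position of the arene (ortho to OMe), enolisation and O-acetylation amount to a cycloaromatisation to the 1-naphthyl acetate.

Step 10
Reactants: 20 5-bromo-8-methoxy-3-methylnaphthalen-1-yl acetate
Product: 22 1-bromo-4,5-dimethoxy-7-methylnaphthalene, via naphthol 21 (not isolated)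
Conditions: K2CO3, MeOH, rt; solvent exchange; MeI (2 equiv), K2CO3 (2 equiv), DMF, rt
Reagents that add atoms: iodomethane, CI
Why: Methanolysis of the aryl acetate and Williamson O-methylation of the freed naphthol 21 give the peri-dimethoxynaphthalene.

Step 11
Reactants: 22 1-bromo-4,5-dimethoxy-7-methylnaphthalene
Product: 23 2-(4,5-dimethoxy-7-methylnaphthalen-1-yl)-4,4,5,5-tetramethyl-1,3,2-dioxaborolane
Conditions: PdCl2(dppf) (3 mol %), B2pin2 (1.2 equiv), KOAc (3 equiv), 1,4-dioxane, 90 °C
Reagents that add atoms: bis(pinacolato)diboron, CC1(C)OB(OC1(C)C)B1OC(C)(C)C(C)(C)O1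
Why: Miyaura borylation of the aryl bromide.

Step 12
Reactants: 13 (R)-8-(benzyloxy)-5-bromo-6-methoxy-2,3-dimethyl-3,4-dihydroisoquinolin-1(2H)-one; 23 2-(4,5-dimethoxy-7-methylnaphthalen-1-yl)-4,4,5,5-tetramethyl-1,3,2-dioxaborolane
Product: 24 (R)-8-(benzyloxy)-5-(4,5-dimethoxy-7-methylnaphthalen-1-yl)-6-methoxy-2,3-dimethyl-3,4-dihydroisoquinolin-1(2H)-one (both rotamers)
Conditions: Pd(OAc)2 (5 mol %), SPhos (10 mol %), K3PO4 (3 equiv), toluene/H2O (10:1), 100 °C
Reagents that add atoms: none
Why: Suzuki–Miyaura coupling with a bulky dialkylbiarylphosphine ligand, suited to a doubly ortho-substituted bromide and a 1-naphthyl boronate, should form the C5–C1' bond as both rotamers.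

Step 13
Reactants: 24 (R)-8-(benzyloxy)-5-(4,5-dimethoxy-7-methylnaphthalen-1-yl)-6-methoxy-2,3-dimethyl-3,4-dihydroisoquinolin-1(2H)-one
Product: 27 (1R,3R)-8-(benzyloxy)-5-(4,5-dimethoxy-7-methylnaphthalen-1-yl)-6-methoxy-1,2,3-trimethyl-1,2,3,4-tetrahydroisoquinoline, via silyl hemiaminal 25 (not isolated), via iminium ion 26 (not isolated)
Conditions: IrCl(CO)(PPh3)2 (2 mol %), (HMe2Si)2O (2.5 equiv), toluene, rt; then MeMgBr (3 equiv), −78 °C → rt
Reagents that add atoms: methylmagnesium bromide, C[Mg]Br
Why: Iridium-catalysed hydrosilylation of the tertiary lactam stops at N,O-silyl hemiaminal 25, which the Grignard reagent ionises to iminium 26 and methylates anti to the pseudoaxial C3 methyl group (A(1,2) strain with N-methyl), setting C1 as R, trans to C3 (reductive alkylation of a tertiary lactam).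

Step 14
Reactants: 27 (1R,3R)-8-(benzyloxy)-5-(4,5-dimethoxy-7-methylnaphthalen-1-yl)-6-methoxy-1,2,3-trimethyl-1,2,3,4-tetrahydroisoquinoline
Product: 28 ancistrocongoline B, (1R,3R)-5-(4,5-dimethoxy-7-methylnaphthalen-1-yl)-6-methoxy-1,2,3-trimethyl-1,2,3,4-tetrahydroisoquinolin-8-ol
Conditions: H2 (1 atm), 10% Pd on carbon, MeOH/EtOAc, rt
Reagents that add atoms: none
Why: Hydrogenolysis of the benzyl ether frees the C8 phenol without affecting the methyl ethers, the amine or the stereocentres.

**Compound list**

1 | (R)-3-aminobutanoic acid | C[C@@H](N)CC(=O)O | starting material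
2 | (R)-4-methylazetidin-2-one | C[C@@H]1CC(=O)N1 | intermediate
3 | (R)-1,4-dimethylazetidin-2-one | C[C@@H]1CC(=O)N1C | intermediate
4 | 1-bromo-3,5-dimethoxybenzene | COc1cc(Br)cc(OC)c1 | starting material
5 | lithium enolate of 3 | C[C@@H]1C=C([O-])N1C.[Li+] | intermediate (not isolated)
6 | 3,5-dimethoxybenzyne (1,2-didehydro-3,5-dimethoxybenzene) | COC1=CC(OC)=CC#C1 | intermediate (not isolated)
7 | aryllithium adduct, (4R)-3-(2-lithio-3,5-dimethoxyphenyl)-1,4-dimethylazetidin-2-one | C[C@@H]1C(c2cc(OC)cc(OC)c2[Li])C(=O)N1C | intermediate (not isolated)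
8 | benzocyclobutenoxide, lithium alkoxide of the formal [2+2] adduct of 5 and 6 (2-azabicyclo[2.2.0]hexane fused to the dimethoxybenzene ring) | C[C@@H]1C2c3cc(OC)cc(OC)c3C2([O-])N1C.[Li+] | intermediate (not isolated)
9 | C4-lithiated lactam, lithium salt of 10 deprotonated at C4 | COc1cc(OC)c2c(c1)[CH-][C@@H](C)N(C)C2=O.[Li+] | intermediate (not isolated)
10 | (R)-6,8-dimethoxy-2,3-dimethyl-3,4-dihydroisoquinolin-1(2H)-one | COc1cc(OC)c2c(c1)C[C@@H](C)N(C)C2=O | intermediate
11 | (R)-5-bromo-6,8-dimethoxy-2,3-dimethyl-3,4-dihydroisoquinolin-1(2H)-one | COc1cc(OC)c2c(c1Br)C[C@@H](C)N(C)C2=O | intermediate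
12 | (R)-5-bromo-8-hydroxy-6-methoxy-2,3-dimethyl-3,4-dihydroisoquinolin-1(2H)-one | COc1cc(O)c2c(c1Br)C[C@@H](C)N(C)C2=O | intermediate
13 | (R)-8-(benzyloxy)-5-bromo-6-methoxy-2,3-dimethyl-3,4-dihydroisoquinolin-1(2H)-one | COc1cc(OCc3ccccc3)c2c(c1Br)C[C@@H](C)N(C)C2=O | intermediate
14 | (E)-but-2-enoic acid (crotonic acid) | C/C=C/C(=O)O | starting material
15 | triphenylphosphine hydrobromide | [Br-].[PH+](c1ccccc1)(c1ccccc1)c1ccccc1 | starting material
16 | (1-carboxypropan-2-yl)triphenylphosphonium bromide (racemic) | CC(CC(=O)O)[P+](c1ccccc1)(c1ccccc1)c1ccccc1.[Br-] | intermediate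
17 | 2-bromo-5-methoxybenzaldehyde | COc1ccc(Br)c(C=O)c1 | starting material
18 | phosphorus ylide, potassium 3-(triphenylphosphoranylidene)butanoate | CC(CC(=O)[O-])=P(c1ccccc1)(c1ccccc1)c1ccccc1.[K+] | intermediate (not isolated)
19 | 4-(2-bromo-5-methoxyphenyl)-3-methylbut-3-enoic acid (E/Z mixture) | COc1ccc(Br)c(C=C(C)CC(=O)O)c1 | intermediate
20 | 5-bromo-8-methoxy-3-methylnaphthalen-1-yl acetate | CC(=O)Oc1cc(C)cc2c(Br)ccc(OC)c12 | intermediate
21 | naphthol, 5-bromo-8-methoxy-3-methylnaphthalen-1-ol | COc1ccc(Br)c2cc(C)cc(O)c12 | intermediate (not isolated)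
22 | 1-bromo-4,5-dimethoxy-7-methylnaphthalene | COc1cc(C)cc2c(Br)ccc(OC)c12 | intermediate
23 | 2-(4,5-dimethoxy-7-methylnaphthalen-1-yl)-4,4,5,5-tetramethyl-1,3,2-dioxaborolane | COc1cc(C)cc2c(B3OC(C)(C)C(C)(C)O3)ccc(OC)c12 | intermediate
24 | (R)-8-(benzyloxy)-5-(4,5-dimethoxy-7-methylnaphthalen-1-yl)-6-methoxy-2,3-dimethyl-3,4-dihydroisoquinolin-1(2H)-one | COc1cc(OCc4ccccc4)c2c(c1-c1ccc(OC)c3c(OC)cc(C)cc13)C[C@@H](C)N(C)C2=O | intermediate
25 | silyl hemiaminal, C1–O–SiMe2–O–SiMe2H derivative of 24 reduced at C1 | COc1cc(OCc4ccccc4)c2c(c1-c1ccc(OC)c3c(OC)cc(C)cc13)C[C@@H](C)N(C)C2O[Si](C)(C)O[SiH](C)C | intermediate (not isolated)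
26 | iminium ion, (R)-8-(benzyloxy)-5-(4,5-dimethoxy-7-methylnaphthalen-1-yl)-6-methoxy-2,3-dimethyl-3,4-dihydroisoquinolin-2-ium siloxanolate | COc1cc(OCc4ccccc4)c2c(c1-c1ccc(OC)c3c(OC)cc(C)cc13)C[C@@H](C)[N+](C)=C2.C[SiH](C)O[Si](C)(C)[O-] | intermediate (not isolated)
27 | (1R,3R)-8-(benzyloxy)-5-(4,5-dimethoxy-7-methylnaphthalen-1-yl)-6-methoxy-1,2,3-trimethyl-1,2,3,4-tetrahydroisoquinoline | COc1cc(OCc4ccccc4)c2c(c1-c1ccc(OC)c3c(OC)cc(C)cc13)C[C@@H](C)N(C)[C@@H]2C | intermediate
28 | ancistrocongoline B, (1R,3R)-5-(4,5-dimethoxy-7-methylnaphthalen-1-yl)-6-methoxy-1,2,3-trimethyl-1,2,3,4-tetrahydroisoquinolin-8-ol | COc1cc(O)c2c(c1-c1ccc(OC)c3c(OC)cc(C)cc13)C[C@@H](C)N(C)[C@@H]2C | target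

**Step count**

Total: 14 steps. Longest linear sequence: 9 steps (1, 2, 3, 4, 5, 6, 12, 13, 14) from 1; the naphthalene branch (steps 7–11) joins at step 12.

**Steps most likely to fail, with fallbacks**

Step 3 (proposed new method). The aryl carbanion of 7 may be quenched by proton transfer, from the amine or from the now benzylic lactam C–H, faster than it closes onto the carbonyl group. That would give arylation without ring expansion. Alternatively 8 may open by C–N instead of C–C cleavage. The fallback keeps a ring expansion but uses known chemistry; it sets out from 4 and comes back at 10. Commercial methyl (S)-3-bromo-2-methylpropanoate is converted with zinc dust (LiCl, THF) into (S)-(3-methoxy-2-methyl-3-oxopropyl)zinc bromide F1. Negishi coupling of F1 with 4 (Pd(OAc)2, SPhos, THF, rt) should give methyl (R)-3-(3,5-dimethoxyphenyl)-2-methylpropanoate F2. Hydrolysis (LiOH, THF/H2O, 0 °C) gives (R)-3-(3,5-dimethoxyphenyl)-2-methylpropanoic acid F3. Intramolecular Friedel–Crafts acylation (trifluoroacetic anhydride, CH2Cl2, 0 °C) gives (R)-5,7-dimethoxy-2-methylindan-1-one F4. A Schmidt reaction (NaN3, MeSO3H, CH2Cl2, 0 °C) then expands the five-membered ring, with migration of the alkyl carbon and retention, to (R)-6,8-dimethoxy-3-methyl-3,4-dihydroisoquinolin-1(2H)-one F5. N-Methylation (NaH, MeI, THF) gives 10.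

Step 13. The hydrosilylation may stall at the hindered, electron-rich aryl lactam carbonyl or run on past the hemiaminal stage, and the facial selectivity of the methyl transfer may erode if the iminium ion is not formed cleanly. The fallback sets out from 24 and comes back at 27. LiAlH4 (THF, reflux) reduces the lactam to (R)-8-(benzyloxy)-5-(4,5-dimethoxy-7-methylnaphthalen-1-yl)-6-methoxy-2,3-dimethyl-1,2,3,4-tetrahydroisoquinoline F6. Oxidation with I2/KOAc (EtOH, reflux) at the benzylic C1 position gives the isolable (R)-8-(benzyloxy)-5-(4,5-dimethoxy-7-methylnaphthalen-1-yl)-6-methoxy-2,3-dimethyl-3,4-dihydroisoquinolin-2-ium iodide F7. Addition of MeMgBr (THF, −78 °C) to this preformed salt, anti to the C3 methyl group, gives 27.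

Step 12. Protodeboronation of the electron-rich naphthyl boronate may outrun transmetallation at the doubly ortho-substituted bromide. The fallback sets out from 22 and 13 and comes back at 24. Bromine–lithium exchange on 22 (n-BuLi, THF, −78 °C) gives (4,5-dimethoxy-7-methylnaphthalen-1-yl)lithium F8. Transmetallation with ZnCl2 gives (4,5-dimethoxy-7-methylnaphthalen-1-yl)zinc chloride F9. Negishi coupling of F9 with 13 (Pd(OAc)2, SPhos, THF, 60 °C) gives 24.

**Further compounds**

F1 | step 3 | (S)-(3-methoxy-2-methyl-3-oxopropyl)zinc bromide | Br[Zn]C[C@@H](C)C(=O)OC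
F2 | step 3 | methyl (R)-3-(3,5-dimethoxyphenyl)-2-methylpropanoate | COc1cc(C[C@@H](C)C(=O)OC)cc(OC)c1
F3 | step 3 | (R)-3-(3,5-dimethoxyphenyl)-2-methylpropanoic acid | COc1cc(C[C@@H](C)C(=O)O)cc(OC)c1
F4 | step 3 | (R)-5,7-dimethoxy-2-methylindan-1-one | COc1cc(OC)c2c(c1)C[C@@H](C)C2=O
F5 | step 3 | (R)-6,8-dimethoxy-3-methyl-3,4-dihydroisoquinolin-1(2H)-one | COc1cc(OC)c2c(c1)C[C@@H](C)NC2=O
F6 | step 13 | (R)-8-(benzyloxy)-5-(4,5-dimethoxy-7-methylnaphthalen-1-yl)-6-methoxy-2,3-dimethyl-1,2,3,4-tetrahydroisoquinoline | COc1cc(OCc4ccccc4)c2c(c1-c1ccc(OC)c3c(OC)cc(C)cc13)C[C@@H](C)N(C)C2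
F7 | step 13 | (R)-8-(benzyloxy)-5-(4,5-dimethoxy-7-methylnaphthalen-1-yl)-6-methoxy-2,3-dimethyl-3,4-dihydroisoquinolin-2-ium iodide | COc1cc(OCc4ccccc4)c2c(c1-c1ccc(OC)c3c(OC)cc(C)cc13)C[C@@H](C)[N+](C)=C2.[I-]
F8 | step 12 | (4,5-dimethoxy-7-methylnaphthalen-1-yl)lithium | COc1cc(C)cc2c([Li])ccc(OC)c12
F9 | step 12 | (4,5-dimethoxy-7-methylnaphthalen-1-yl)zinc chloride | COc1cc(C)cc2c([Zn]Cl)ccc(OC)c12
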